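**Retrosynthetic overview**
1. Pleiogenone A (8) ⇐ anti (SN2) hydrolysis at C4 of the cis-epoxy enone 7 (4,5-epoxy-6-hydroxy-6-alkylcyclohex-2-enone).
2. 7 ⇐ Stork–Danheiser carbonyl transposition of β-methoxy enone 6 (the OMe-bearing carbon becomes the C1 ketone).
3. 6 ⇐ 1,2-addition, anti to the epoxide, of the (Z)-heptadec-8-enyl organocerium (bromide 5 from oleic acid) to epoxy-quinone monoketal 3, then ketal hydrolysis.
4. 3 ⇐ organocatalytic enantioselective nucleophilic epoxidation of achiral p-quinone monoketal 2 ⇐ 2,4-dimethoxyphenol.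
5. Rings: the carbocycle is taken intact from the arene (dearomatised in step 1); the oxirane is made in step 2 and opened in the last step.

Assumption: the quinidine-derived catalyst A gives (1R,6S)-3; if the opposite sense is found, the quinine-derived pseudoenantiomer is used. Catalyst A is prepared separately and not counted.

**Step 1**
Reactants: 1, 2,4-dimethoxyphenol
Product: 2, 2,4,4-trimethoxycyclohexa-2,5-dien-1-one
Conditions: PhI(OAc)2 (1.1 equiv), MeOH, 0 °C, 30 min; NaHCO3 work-up
Reagents that add atoms: methanol, CO
Why: Iodine(III) oxidative dearomatisation (Pelter-type); methanol traps the para, OMe-bearing carbon of the aryloxy-iodane to give the achiral p-quinone monoketal.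

**Step 2**
Reactants: 2, 2,4,4-trimethoxycyclohexa-2,5-dien-1-one
Product: 3, (1R,6S)-3,5,5-trimethoxy-7-oxabicyclo[4.1.0]hept-3-en-2-one (the 5,6-epoxide of 2)
Conditions: catalyst A (10 mol%), TBHP (1.5 equiv, decane), 1 M aq. NaOH (0.2 equiv), toluene, −20 °C. Catalyst A is N-benzyl-9-deoxy-9-epi-[3-(3,5-bis(trifluoromethyl)phenyl)ureido]quinidinium bromide, i.e. quinidine with C9–OH replaced (with inversion) by NHC(O)NHAr and the quinuclidine N benzylated.
Reagents that add atoms: tert-butyl hydroperoxide, CC(C)(C)OO
Why: Proposed new method: bifunctional urea/quaternary-ammonium ion-pair epoxidation applied to a 2-alkoxy p-quinone monoketal, a substrate class on which it has not been shown. The urea N–H pair docks the C1 carbonyl (and C2–OMe), and the ammonium delivers tBuOO⁻ to one face of C5 (C3 is deactivated by the α-OMe). The enolate then closes on O–O with loss of tBuO⁻ (Weitz–Scheffer), setting both oxirane carbons in one event. The closest known reactions are the cinchona phase-transfer Weitz–Scheffer epoxidation of p-quinone monoketals and urea/guanidinium bifunctional epoxidation of chalcones and 1,4-naphthoquinones.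

**Step 3**
Reactants: 4, oleic acid [(9Z)-octadec-9-enoic acid]
Product: 5, (8Z)-1-bromoheptadec-8-ene
Conditions: N-hydroxypyridine-2-thione, DCC, DMAP (cat.), CH2Cl2, dark, 0 °C → rt; then BrCCl3, hν (W lamp), 20 °C
Reagents that add atoms: bromotrichloromethane, BrC(Cl)(Cl)Cl
Why: Barton decarboxylative bromination; the primary radical from the thiohydroxamate ester abstracts Br from BrCCl3, and the remote Z-alkene keeps its geometry.

**Step 4**
Reactants: 3, (1R,6S)-3,5,5-trimethoxy-7-oxabicyclo[4.1.0]hept-3-en-2-one; 5, (8Z)-1-bromoheptadec-8-ene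
Product: 6, (1S,5R,6R)-5-[(8Z)-heptadec-8-en-1-yl]-5-hydroxy-4-methoxy-7-oxabicyclo[4.1.0]hept-3-en-2-one (tertiary OH cis to the epoxide)
Conditions: 5, Mg, THF, 45 °C; CeCl3, THF, −78 °C; then 3, −78 °C, 1 h; aq. NH4Cl; then 5% aq. oxalic acid, THF, 0 °C → rt
Reagents that add atoms: water, O (oxygen of the new C=O; the alkyl group comes from 5)
Why: Organocerium (Imamoto-type Grignard) 1,2-addition to the α,β-epoxy ketone occurs anti to the epoxide oxygen, which sets the quaternary carbinol (R) with OH cis to the oxirane; mild acid then cleaves the vinylogous ortho-ester ketal at the ketal carbon to give the β-methoxy enone.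

**Step 5**
Reactants: 6
Product: 7, (1R,2R,6R)-2-[(8Z)-heptadec-8-en-1-yl]-2-hydroxy-7-oxabicyclo[4.1.0]hept-4-en-3-one [= (4R,5R,6R)-4,5-epoxy-6-hydroxy-6-alkylcyclohex-2-enone]
Conditions: DIBAL-H (3 equiv), THF, −78 °C; then 0.5 M aq. H2SO4, THF, 0 °C, 20 min
Reagents that add atoms: water, O (oxygen of the new C=O)
Why: Stork–Danheiser transposition; 1,2-reduction of the vinylogous ester carbonyl, then acid ionisation and enol-ether hydrolysis, moves the ketone next to the quaternary carbinol, and the new carbinol is eliminated so no stereocentre is touched.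

**Step 6**
Reactants: 7
Product: 8, pleiogenone A, (4S,5R,6R)-6-[(8Z)-heptadec-8-en-1-yl]-4,5,6-trihydroxycyclohex-2-en-1-one
Conditions: 0.2 M HClO4, THF/H2O (2:1), 23 °C; NaHCO3
Reagents that add atoms: water, O
Why: Acid-catalysed SN2 epoxide hydrolysis at the allylic, less hindered C4 (C5 is neopentyl-like) inverts C4 to S, giving the 4,5-trans diol while C5–O stays cis to C6–OH.

**Compound list**
1 | 2,4-dimethoxyphenol | COc1ccc(O)c(OC)c1 | starting material
2 | 2,4,4-trimethoxycyclohexa-2,5-dien-1-one | COC1=CC(OC)(OC)C=CC1=O | intermediate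
3 | (1R,6S)-3,5,5-trimethoxy-7-oxabicyclo[4.1.0]hept-3-en-2-one | O=C1C(OC)=CC(OC)(OC)[C@H]2O[C@@H]12 | intermediate
4 | oleic acid | CCCCCCCC/C=C\CCCCCCCC(=O)O | starting material
5 | (8Z)-1-bromoheptadec-8-ene | CCCCCCCC/C=C\CCCCCCCBr | intermediate
6 | (1S,5R,6R)-5-[(8Z)-heptadec-8-en-1-yl]-5-hydroxy-4-methoxy-7-oxabicyclo[4.1.0]hept-3-en-2-one | CCCCCCCC/C=C\CCCCCCC[C@]1(O)C(OC)=CC(=O)[C@H]2O[C@@H]12 | intermediate
7 | (1R,2R,6R)-2-[(8Z)-heptadec-8-en-1-yl]-2-hydroxy-7-oxabicyclo[4.1.0]hept-4-en-3-one | CCCCCCCC/C=C\CCCCCCC[C@]1(O)C(=O)C=C[C@H]2O[C@@H]12 | intermediate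
8 | pleiogenone A | CCCCCCCC/C=C\CCCCCCC[C@]1(O)C(=O)C=C[C@H](O)[C@H]1O | target

**Totals**
Total steps: 6 (steps 5 and 6 use the same aqueous acid and can be run in one pot, giving 5).
Longest linear sequence: 5 (1 → 2 → 3 → 6 → 7 → 8).

**Steps most likely to fail**
1. Step 2 (proposed new epoxidation): the ee or rate may be poor on this substrate. Fallback: drop the H-bond-directed design and use the known plain ion-pair phase-transfer Weitz–Scheffer epoxidation of p-quinone monoketals (N-benzylcinchonidinium or cinchoninium chloride, TBHP, NaOH, toluene), upgrading ee by recrystallising 3 or 6.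
2. Step 4: ketal hydrolysis could place the carbonyl on the wrong carbon (C=O next to the carbinol, OMe at the former ketal carbon), or the addition could be unclean. Fallback: reverse the order. Hydrolyse 3 first to 5,6-epoxy-2-methoxy-1,4-benzoquinone, then add the organocerium to C1; the C4 carbonyl is a deactivated vinylogous ester, so the enol-ether position is fixed before the C–C bond is made.
3. Step 6: the acid-sensitive hydroxy enone may give the wrong regiochemistry or side reactions. Fallback: open the epoxide before the transposition. In 6 the target-C4 carbon is α to the ketone, so SN2 opening with CsOAc/AcOH gives the trans acetoxy alcohol. DIBAL-H then reduces the ketone and removes the acetate, and acid completes the Stork–Danheiser step directly to 8.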